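**Retrosynthetic overview** (guaiane numbering; primed atoms belong to the half that carries the spiro centre)
1. Ainsliadimer A opens by retro-aldol (C3–C4'), retro-hydration and retro-hetero-Diels–Alder (O–C4, C15–C15') into two molecules of dehydrozaluzanin C. The central cyclopentane is therefore made last.
2. Dehydrozaluzanin C comes from dehydrocostus lactone by oxidation at C3. That lactone comes from a 4-oxo lactone by adding C15 and C13, and the 4-oxo lactone from a bicyclic C4-enone by oxygenation at C6 and lactonisation.
3. The bicyclic enone comes from an achiral 2-alkenylcyclopentenone and methylenecyclopropane by a nickel-catalysed (4+3) cycloaddition that makes C1–C10 and C7–C8 in one operation.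
4. Enabling feature: in each seven-membered ring the segment C10(=C14H2)–C9H2–C8H2 is methylenecyclopropane opened at its proximal bond. It bridges C1 and C7, the ends of the path C1–C5–C6–C7, which can be written as an s-cis diene cross-conjugated with a ketone at C4 of the five-membered ring.
5. Ring order: cyclopentenone (bought), seven-membered ring, γ-lactone, dihydropyran (temporary), central cyclopentane.

Key step: step 5

Remark on descriptors: α is the face of H-1, H-5 and H-7 of the guaianolide units.
Note: the sense of induction of the chiral ligand in step 5 cannot be derived from precedent. The ligand enantiomer that leads to the drawn cycloadduct is to be assigned by a test reaction.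

Step 1
Reactants: 1 cyclopent-2-en-1-one
Product: 2 2-iodocyclopent-2-en-1-one
Conditions: I2, pyridine, CH2Cl2, 0 °C to rt
Reagents that add atoms: iodine, [I][I]
Why: α-Iodination of an enone by the addition–elimination (Baylis–Hillman-type) pathway, in which pyridine adds to the β-carbon, the enolate is iodinated and pyridine is expelled, so that iodine sits only on the later C5 and no stereocentre is formed.

Step 2
Reactants: 3 methyl but-3-enoate; 4 vinylboronic acid pinacol ester
Product: 5 methyl (E)-4-(4,4,5,5-tetramethyl-1,3,2-dioxaborolan-2-yl)but-3-enoate
Conditions: second-generation Grubbs catalyst RuCl2(=CHPh)(H2IMes)(PCy3) (cat.), 1,4-benzoquinone (cat.), CH2Cl2, 40 °C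
Reagents that add atoms: none
Why: Olefin cross-metathesis of a vinyl boronate with an unhindered terminal alkene should give the E-alkenyl boronate while ethene escapes, and benzoquinone suppresses ruthenium-hydride migration of the β,γ-double bond.

Step 3
Reactants: 2 2-iodocyclopent-2-en-1-one; 5 the E-alkenyl boronate
Product: 6 methyl (E)-4-(5-oxocyclopent-1-en-1-yl)but-3-enoate (dienone)
Conditions: PdCl2(dppf) (cat.), K3PO4, THF/H2O, rt
Reagents that add atoms: none
Why: Suzuki–Miyaura coupling of an α-iodoenone with an alkenyl boronate keeps the E geometry, and the mild phosphate base at room temperature should leave the skipped ester (acidic C11 protons) unisomerised.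

Step 4
Reactants: 7 3-chloro-2-methylprop-1-ene
Product: 9 methylenecyclopropane, via 1-methylcyclopropene 8 (not isolated)
Conditions: NaNH2, THF, 65 °C; gas stream through t-BuOK/DMSO; condensed at −78 °C
Reagents that add atoms: none
Why: Base-induced α-elimination of the allylic chloride gives a vinylcarbene that closes to 1-methylcyclopropene, which the alkoxide isomerises to the less strained exocyclic isomer (classical dehydrochlorination route).

Step 5
Reactants: 6 dienone; 9 methylenecyclopropane
Product: 10 bicyclic enone methyl 4-oxo-13,15-dinorguaia-5,10(14)-dien-12-oate (1α-H 7α-H)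
Conditions: Ni(cod)2 (10 mol %), TADDOL-derived N,N-dimethylphosphoramidite (12 mol %, as whichever enantiomer delivers the 1α-H,7α-H product), 9 (5 equiv), toluene, sealed tube, 40 °C, 6 added slowly
Reagents that add atoms: none
Why: Proposed new method: zerovalent nickel should bind the s-cis dienone 6 and the strained alkene of 9 and couple them oxidatively between the enone β-carbon C1 and the sp2 ring carbon C10 to give a divalent cyclopropylcarbinyl-nickel dienolate; β-carbon elimination then breaks the proximal C10–C8 bond with release of ring strain, restores C10=C14 as the exocyclic methylene and moves nickel to C8, and C(sp3)–C(allyl) reductive elimination at C7 of the η3-allyl form (C5–C6–C7) of the dienolate gives 10 and returns zerovalent nickel. The closest known reaction types are the Ni(cod)2-catalysed (3+2) cycloaddition of methylenecyclopropane to acrylates and related electron-poor alkenes, which passes through the same first two events with the same orientation (sp2 ring carbon to the β-carbon), the nickel-catalysed (4+3) and (3+2+2) cycloadditions of ethyl cyclopropylideneacetate, and the palladium-catalysed enantioselective intramolecular (4+3) cycloaddition of alkylidenecyclopropanes to dienes with phosphoramidite ligands; new are the parent hydrocarbon as three-carbon partner of a diene, the vinylogous closure at C7 and the intermolecular asymmetric version. One ring is closed, the seven-membered carbocycle, by reductive elimination from the ring-expanded nickelacycle, so that 9 enters as the C10–C9–C8 unit of a formal (4+3) cycloaddition. Both new bonds are made on the nickel-bound face of the diene, and since H-1 (ring alkene) and H-7 (E alkene) both occupy inside positions of the s-cis diene they must end up cis on the new ring, which fixes C7 relative to C1, while the absolute sense (bonding on the β-face) is controlled by the chiral phosphoramidite in the oxidative coupling. The step needs regioselectivity, secured by the C4 ketone that makes C1 the only acceptor terminus of the diene, and (4+3) over (3+2) closure, secured by C5 being fully substituted (closure there would build a quaternary centre next to the ketone, whereas C7 is an unhindered secondary allyl terminus) and helped by the bulky π-acidic ligand. The isolated ester and the product enone, a trisubstituted and poorer acceptor than 6, should not compete.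

Step 6
Reactants: 10 bicyclic enone
Product: 12 methyl 6α-hydroxy-4-oxo-13,15-dinorguai-10(14)-en-12-oate (hydroxy ester), via β-boryl ketone 11 (not isolated)
Conditions: CuCl (cat.), Xantphos (cat.), NaOt-Bu (cat.), B2pin2, MeOH (2 equiv), THF, rt; then NaBO3·4H2O, THF/H2O, rt
Reagents that add atoms: bis(pinacolato)diboron, CC1(C)OB(OC1(C)C)B1OC(C)(C)C(C)(C)O1 (boron of 11 only); sodium perborate, [Na+].[Na+].O[B-]1(O)OO[B-](O)(O)OO1 (oxygen on C6)
Why: Copper-catalysed conjugate borylation touches only the polarised C5=C6 bond and not the isolated C10=C14 alkene, boron and then the proton should enter from the open α-face (it carries only the axial H-1 and H-7, whereas the C8–C10 bridge and the CH2CO2Me arm lie on the β-face), and perborate oxidation replaces boron by oxygen with retention, which sets 6α-OH and 5α-H.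

Step 7
Reactants: 12 hydroxy ester
Product: 13 4-oxo-13,15-dinorguai-10(14)-en-12,6α-olide (keto lactone)
Conditions: camphorsulfonic acid (cat.), toluene, 50 °C
Reagents that add atoms: none
Why: Acid-catalysed 5-exo-trig lactonisation of the γ-hydroxy ester closes the trans-fused lactone, and C5, which can equilibrate through the enol of the C4 ketone, should stay 5α-H because only this epimer keeps C4, O-6 and C11 all pseudo-equatorial on the seven-membered ring (cis-anti-trans array rather than a strained trans-syn-trans array).

Step 8
Reactants: 13 keto lactone
Product: 14 13-norguaia-4(15),10(14)-dien-12,6α-olide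
Conditions: Zn, CH2Br2, TiCl4, THF/CH2Cl2, 0 °C to rt
Reagents that add atoms: dibromomethane, BrCBr
Why: Lombardo methylenation with the non-basic zinc–titanium gem-dimetallic reagent converts the ketone selectively over the lactone and avoids the enolate that would epimerise C5 or expel the β-acyloxy group.

Step 9
Reactants: 14 13-nor lactone
Product: 17 dehydrocostus lactone, via Mannich base 15 (not isolated), via methiodide 16 (not isolated)
Conditions: LiN(i-Pr)2, THF, −78 °C; CH2=NMe2+ I−, −78 °C to rt; MeI, THF/MeOH, rt; aq. NaHCO3/CH2Cl2, rt
Reagents that add atoms: N,N-dimethylmethyleneiminium iodide (Eschenmoser's salt), C=[N+](C)C.[I-]; iodomethane, C[I] (methyl group of 16 only)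
Why: Eschenmoser methylenation, in which the lactone enolate undergoes a Mannich reaction with the iminium salt and quaternisation followed by mild base-induced elimination gives the α-methylene lactone, so that the transient C11 stereocentre is of no consequence.

Step 10
Reactants: 17 dehydrocostus lactone
Product: 18 isozaluzanin C (3α-hydroxy)
Conditions: SeO2 (cat.), t-BuOOH, CH2Cl2, 0 °C to rt
Reagents that add atoms: tert-butyl hydroperoxide, CC(C)(C)OO
Why: Selenium dioxide allylic hydroxylation (ene reaction, then 2,3-sigmatropic shift) should pick the C3 methylene next to the exposed C4=C15 alkene, leave the electron-poor C11=C13 alkene untouched and deliver oxygen from the convex α-face, and the C3 configuration is erased in step 11.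

Step 11
Reactants: 18 isozaluzanin C
Product: 19 dehydrozaluzanin C
Conditions: Dess–Martin periodinane, CH2Cl2, 0 °C
Reagents that add atoms: none
Why: Dess–Martin oxidation of the allylic alcohol under neutral conditions gives the sensitive α-methylene ketone without touching any stereocentre.

Step 12
Reactants: 19 dehydrozaluzanin C (two molecules)
Product: 20 spiro-dihydropyran dimer (O on C4 α)
Conditions: 1,1'-bi-2-naphthol (1 equiv), neat film, 50 °C
Reagents that add atoms: none
Why: Hydrogen-bond-promoted hetero-Diels–Alder dimerisation of an α-methylene ketone, in which the fixed s-cis O=C3'–C4'=C15' unit of one molecule adds to C4=C15 of the other with the usual orientation (O to C4, C15' to C15) from the convex α-face to set the spiro centre C4, while any minor enantiomer is diverted largely into a separable heterochiral dimer, which upgrades the enantiomeric purity.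

Step 13
Reactants: 20 spiro-dihydropyran dimer
Product: 21 4α-hydroxy-3,3'-diketone (opened dimer)
Conditions: 1 M aq. HCl, THF, rt
Reagents that add atoms: water, O
Why: Acid hydrolysis of the cyclic enol ether (protonation at C4', hydration of the oxocarbenium ion, opening of the hemiketal) frees the C3' ketone and the tertiary 4α-OH with the C4–O bond intact, and the new epimerisable C4' centre is reset in step 14.

Step 14
Reactants: 21 opened dimer
Product: 22 ainsliadimer A
Conditions: DBU, CH2Cl2, 0 °C
Reagents that add atoms: none
Why: Intramolecular aldol addition (5-enolexo-exo-trig) of the more substituted C4' enolate to the C3 ketone, in which the two-carbon tether on the β-face of C4 enforces a cis-fused bicyclo[3.3.0]octane (3α-OH), and which sets the spiro centre C4'.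

**Compound list**
1 | cyclopent-2-en-1-one | O=C1C=CCC1 | starting material
2 | 2-iodocyclopent-2-en-1-one | O=C1CCC=C1I | intermediate
3 | methyl but-3-enoate | C=CCC(=O)OC | starting material
4 | vinylboronic acid pinacol ester | C=CB1OC(C)(C)C(C)(C)O1 | starting material
5 | methyl (E)-4-(4,4,5,5-tetramethyl-1,3,2-dioxaborolan-2-yl)but-3-enoate | COC(=O)C/C=C/B1OC(C)(C)C(C)(C)O1 | intermediate
6 | methyl (E)-4-(5-oxocyclopent-1-en-1-yl)but-3-enoate | COC(=O)C/C=C/C1=CCCC1=O | intermediate
7 | 3-chloro-2-methylprop-1-ene | C=C(C)CCl | starting material
8 | 1-methylcyclopropene | CC1=CC1 | intermediate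
9 | methylenecyclopropane | C=C1CC1 | intermediate
10 | methyl 4-oxo-13,15-dinorguaia-5,10(14)-dien-12-oate (1α-H, 7α-H; bicyclo[5.3.0]decane, C4 ketone, C5=C6, exocyclic C10=CH2, β-CH2CO2Me on C7) | O=C1CC[C@H]2C(=C)CC[C@@H](CC(=O)OC)C=C12 | intermediate
11 | 6α-pinacolboryl ketone (1α-H, 5α-H, 6β-H, 7α-H) | O=C1CC[C@H]2C(=C)CC[C@@H](CC(=O)OC)[C@H](B3OC(C)(C)C(C)(C)O3)[C@@H]12 | intermediate
12 | methyl 6α-hydroxy-4-oxo-13,15-dinorguai-10(14)-en-12-oate (1α-H, 5α-H, 6β-H, 7α-H) | O=C1CC[C@H]2C(=C)CC[C@@H](CC(=O)OC)[C@H](O)[C@@H]12 | intermediate
13 | 4-oxo-13,15-dinorguai-10(14)-en-12,6α-olide (trans lactone, cis hydroazulene) | O=C1CC[C@H]2C(=C)CC[C@H]3CC(=O)O[C@@H]3[C@@H]12 | intermediate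
14 | 13-norguaia-4(15),10(14)-dien-12,6α-olide | C=C1CC[C@H]2C(=C)CC[C@H]3CC(=O)O[C@@H]3[C@@H]12 | intermediate
15 | 13-dimethylaminoguaia-4(15),10(14)-dien-12,6α-olide (C11 not defined, both epimers converge) | C=C1CC[C@H]2C(=C)CC[C@H]3C(CN(C)C)C(=O)O[C@@H]3[C@@H]12 | intermediate
16 | trimethylammonium iodide of 15 (C11 not defined) | C=C1CC[C@H]2C(=C)CC[C@H]3C(C[N+](C)(C)C)C(=O)O[C@@H]3[C@@H]12.[I-] | intermediate
17 | dehydrocostus lactone, guaia-4(15),10(14),11(13)-trien-12,6α-olide | C=C1CC[C@H]2C(=C)CC[C@H]3C(=C)C(=O)O[C@@H]3[C@@H]12 | intermediate
18 | isozaluzanin C, 3α-hydroxy derivative of 17 | C=C1[C@H](O)C[C@H]2C(=C)CC[C@H]3C(=C)C(=O)O[C@@H]3[C@@H]12 | intermediate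
19 | dehydrozaluzanin C, 3-oxo derivative of 17 | C=C1C(=O)C[C@H]2C(=C)CC[C@H]3C(=C)C(=O)O[C@@H]3[C@@H]12 | intermediate
20 | hetero-Diels–Alder dimer (dihydropyran O–C4–C15–C15'–C4'=C3', spiro at C4, O α) | C=C1C(=O)O[C@@H]2[C@@H]3[C@@H](CC(=O)[C@]34CCC5=C(O4)C[C@H]6C(=C)CC[C@H]7C(=C)C(=O)O[C@@H]7[C@@H]56)C(=C)CC[C@@H]12 | intermediate
21 | opened dimer, 4α-hydroxy-3,3'-dione joined C15–C15' (C4' epimerisable, not defined) | C=C1C(=O)O[C@@H]2[C@@H]3[C@@H](CC(=O)[C@]3(O)CCC4C(=O)C[C@H]5C(=C)CC[C@H]6C(=C)C(=O)O[C@@H]6[C@@H]45)C(=C)CC[C@@H]12 | intermediate
22 | ainsliadimer A | C=C1C(=O)O[C@@H]2[C@@H]3[C@@H](C[C@@]4(O)[C@]3(O)CC[C@]43C(=O)C[C@H]4C(=C)CC[C@H]5C(=C)C(=O)O[C@@H]5[C@H]43)C(=C)CC[C@@H]12 | target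

**Total step count:** 14. **Longest linear sequence:** 12 (steps 1, 3 and 5 to 14).

**Steps most likely to fail**

1. **Step 5 (Proposed new method).**
   - What may go wrong: ring closure at C5 instead of C7, which gives (3+2) instead of (4+3); distal instead of proximal opening of the cyclopropane once a phosphorus ligand sits on nickel; oligomerisation of 9; weak discrimination of the diene faces.
   - The fallback sets out from 6 and comes back at 14. Dienone 6 is combined with commercial ethyl cyclopropylideneacetate under Ni(cod)2/PPh3 in toluene. This is the acceptor-substituted alkylidenecyclopropane for which nickel-catalysed seven-membered-ring cycloadditions with dienes and alkynes are established.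
   - The ester fixes the polarity of the coupling (its β-carbon, the later C10, bonds to C1). The product is the racemic ylideneacetate cycloadduct F1, whose enantiomers are separated on a chiral stationary phase.
   - The 1α-H,7α-H enantiomer is taken through the conditions of steps 6 and 7. This passes through the β-boryl ketone F2 and the hydroxy diester F3 and ends at the ylideneacetate keto lactone F4. The β,β-disubstituted enoate is by far the poorer acceptor and stays inert.
   - Ozonolysis (O3, CH2Cl2/MeOH, −78 °C; Me2S) removes the activating group and gives the 4,10-diketo lactone F5. A twofold Lombardo methylenation under the conditions of step 8 then installs C14 and C15 together and gives 14.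

2. **Step 6.**
   - What may go wrong: slow borylcupration of the α,β-disubstituted enone, base-induced γ-deprotonation at C7, or loss of the new β-oxygen by elimination during the oxidation.
   - The fallback sets out from 10 and comes back at 12. Weitz–Scheffer epoxidation (t-BuOOH, DBU, CH2Cl2, 0 °C) from the open α-face, again selective for the enone, gives the 5α,6α-epoxy ketone F6.
   - Reductive opening of the α,β-epoxy ketone with the selenide reagent from (PhSe)2 and NaBH4 (EtOH, AcOH, 0 °C) cleaves the C5–O bond only. This leaves the 6α-hydroxy ketone 12.

3. **Step 8.**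
   - What may go wrong: enolisation of the β-acyloxy ketone with expulsion of the lactone oxygen, or incomplete reaction of the hindered ketone.
   - The fallback sets out from 13 and comes back at 14. It is a two-stage Peterson olefination.
   - The weakly basic organocerium reagent from Me3SiCH2MgCl and CeCl3 (THF, −78 °C) adds to the ketone from the α-face to give the β-hydroxysilane F7. HF·pyridine (THF, 0 °C) then induces elimination to 14.

**Further compounds**
F1 | step 5 | ethyl ylideneacetate cycloadduct, C10=CH–CO2Et analogue of 10 (alkene geometry not defined, removed later) | O=C1CC[C@H]2C(=CC(=O)OCC)CC[C@@H](CC(=O)OC)C=C12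
F2 | step 5 | 6α-pinacolboryl ketone of the ylideneacetate series | O=C1CC[C@H]2C(=CC(=O)OCC)CC[C@@H](CC(=O)OC)[C@H](B3OC(C)(C)C(C)(C)O3)[C@@H]12
F3 | step 5 | 6α-hydroxy diester of the ylideneacetate series | O=C1CC[C@H]2C(=CC(=O)OCC)CC[C@@H](CC(=O)OC)[C@H](O)[C@@H]12
F4 | step 5 | ylideneacetate keto lactone | O=C1CC[C@H]2C(=CC(=O)OCC)CC[C@H]3CC(=O)O[C@@H]3[C@@H]12
F5 | step 5 | 4,10-dioxo-13,14,15-trinorguaian-12,6α-olide | O=C1CC[C@H]2C(=O)CC[C@H]3CC(=O)O[C@@H]3[C@@H]12
F6 | step 6 | methyl 5α,6α-epoxy-4-oxo-13,15-dinorguai-10(14)-en-12-oate | O=C1CC[C@H]2C(=C)CC[C@@H](CC(=O)OC)[C@@H]3O[C@]123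
F7 | step 8 | 4β-hydroxy-4α-(trimethylsilylmethyl) lactone | C[Si](C)(C)C[C@]1(O)CC[C@H]2C(=C)CC[C@H]3CC(=O)O[C@@H]3[C@@H]12
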